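The numbers in the tables were generated by integration with constants of no real substance; noise was put on by code.

Start from 12 %: that is the south-west reading at 8.00 min. The earlier readings stand closer to the scatter of 1.5 percentage points, and I expect the later ones to have used more of the partner, so build on this one.

| flask | starting material | partner | scavenger | remark | time |
|---|---|---|---|---|---|
| south-west | 0.075 M (in portions, 4) | 0.030 M | 0.060 M | run made earlier; portions every 1.5 min |  |
| theta | 0.050 M (in portions, 4) | 0.0300 M | 0.0600 M | the portions of starting material follow each other after 1.5 min, the first at the start | 1.0 h |
| delta | 0.050 M (in portions, 4) | 0.0500 M | 0.0600 M | the portions of starting material follow each other after 1.5 min, the first at the start | 1.0 h |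
| eta | 0.050 M (in portions, 4) | 0.0800 M | 0.0600 M | the portions of starting material follow each other after 1.5 min, the first at the start | 1.0 h |
| epsilon | 0.050 M (in portions, 4) | 0.100 M | 0.0600 M | the portions of starting material follow each other after 1.5 min, the first at the start | 1.0 h |

south-west run (percent of the starting material charged)

| time / min | single product / % |
|---|---|
| 1.50 | 1 |
| 3.00 | 4 |
| 5.00 | 5 |
| 8.00 | 12 |
| 12.0 | 14 |
| 20.0 | 18 |

(each reading ± 1.5 percentage points)

- "hardly changes" means that all values lie within two and a half points (for a concentration: within two and a half percent of the largest)

- [single product] at the end for theta, delta, eta, epsilon, in this order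
- the course of these numbers from the first flask to the last (rises, then falls / falls, then rises / rises all the way / hardly changes / falls all the way)

Count turnovers. First correct the clock: the portions enter on average 2.25 min after the start. Then divide the remaining time by the fraction converted, taking the single product read as that fraction. This gives the turnover time, the time a starting-material molecule needs for one pseudo-first-order turnover at c(partner) = 0.030 M: 47.9 min. Treat it as a reading, since the scatter is 1.5 points.

Next scale it. Turnovers go with c(partner), so for theta, with the partner held at its charge, the count reckons to 1.25 in 1.0 h.

Now suppose, as the word "single" hints, that the single product takes a second partner just as fast. The share of single product is then x·exp(−x), where x is the turnover count, and it tops at x equal to one.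

The weak link is the partner held at its charge. Two steps on the whole charge can take 0.100 M, as much as epsilon holds, and eta holds less. So reforge the link: let the partner fall far, and take its mean as half its charge. That halves every count.

| flask | c(partner) charged | x | c(single product) |
|---|---|---|---|
| theta | 0.0300 M | 0.626 | 0.0167 M |
| delta | 0.0500 M | 1.04 | 0.0184 M |
| eta | 0.0800 M | 1.67 | 0.0157 M |
| epsilon | 0.100 M | 2.09 | 0.0129 M |

Commit to this: my row rises, then falls, and turns near c(partner) = 0.0479 M.

The forecast differs. It gives 0.011 M, 0.016 M, 0.021 M and 0.023 M, and its course rises all the way: “Product rises throughout, with diminishing gains”.

The flasks give 0.0163 M, 0.0194 M, 0.0187 M and 0.0166 M; the course rises, then falls.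

    starting material + partner → single product + released group (k = 0.0128 L mol⁻¹ s⁻¹)
    partner + single product → double product + released group (k = 0.0111 L mol⁻¹ s⁻¹)
    partner + released group ⇌ idle adduct, settled at all times (K = 1990 L mol⁻¹)
    scavenger + released group → scavenged by-product (k = 4.03 L mol⁻¹ s⁻¹)

The row turns at c(partner) = 0.059 M. Read the count back from what remains, as the logarithm of charge over rest. Delta, with 40 % of its starting material left, has made 0.916 turnovers against the 1.04 reckoned from the turnover time. Epsilon, with 16 % left, has made 1.83 against 2.09, and its double product stands at 50.7 %.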